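At early times, the thing to watch is how ring and open dimer divide the substrate.

| flask | substrate | remark | time |
|---|---|---|---|
| Monday's | 0.10 M | run made earlier |  |
| Wednesday's | 0.050 M | run made earlier |  |
| summer | 0.10 M | plug flow through a tube for 5.0 d, no back-mixing | 5.0 d |
| dawn | 0.10 M | a closed flask charged with all of it at once and left for 5.0 d | 5.0 d |
| winter | 0.10 M | one stirred flow tank at steady state, fed with the mixture as stated, mean residence time 5.0 d |  |
| dusk | 0.10 M | a single well-mixed tank run continuously and read at steady state, 25.0 d in it on average |  |

Monday's run (percent of the substrate charged)

| time / d | ring / % | open dimer / % | open trimer / % |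
|---|---|---|---|
| 0.167 | 7 | 6 | 2 |
| 0.500 | 14 | 14 | 2 |
| 0.833 | 16 | 15 | 2 |
| 1.25 | 18 | 15 | 0 |
| 1.67 | 26 | 16 | 5 |
| 2.50 | 21 | 14 | 0 |
| 3.00 | 26 | 13 | 0 |

Wednesday's run (percent of the substrate charged)

| time / h | ring / % | open dimer / % | open trimer / % |
|---|---|---|---|
| 3.00 | 4 | 5 | 1 |
| 6.00 | 9 | 5 | 0 |
| 10.0 | 11 | 7 | 0 |
| 15.0 | 15 | 8 | 0 |
| 20.0 | 19 | 10 | 0 |
| 25.0 | 19 | 12 | 4 |

(scatter of a reading: 2 percentage points)

- percent here means substrate units held: one open dimer counts as two
- percent here means substrate units held: one open trimer counts as three
- the stated concentrations are those of everything mixed, before any reaction; amounts are the same in each set-up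
- the earlier runs were made in a closed, stirred flask
- a reading or a percentage of ring counts all its forms, free or not

- the set-up with the highest share of ring in all that became ring or open dimer or open trimer, at the outlet or at the end ("none" if the first two lie within 2 percentage points) (summer / dawn / winter / dusk / none)
- share of ring in all that became ring or open dimer or open trimer, at the outlet or at the end, summer
- share of ring in all that became ring or open dimer or open trimer, at the outlet or at the end, dawn
- share of ring in all that became ring or open dimer or open trimer, at the outlet or at the end, winter
- share of ring in all that became ring or open dimer or open trimer, at the outlet or at the end, dusk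

1. **Ring as the main step.** Taken by itself, ring has a share of 100 %, and Monday's first reading puts its first-order constant near 0.419 d⁻¹.

2. **Open dimer added.** At 0.833 d, Monday's ring-to-dimer ratio reads 1.07, while Wednesday's, at the same clock and with half the charge, reads about twice that, so open dimer is taken as second order. Wednesday's pairs, summed with the charge as level, read 0.0819 M for the crossing level, the substrate level at which ring and open dimer gain substrate units equally (a selectivity factor expressed as a concentration). At level S, with these two steps, ring takes crossing/(crossing + S) of what the two form. Integrated from the charge down to no substrate, an end that my reckoning assumes for 5.0 d, this gives (crossing/charge) ln(1 + charge/crossing), which is 65.4 % for dawn and for summer, plug flow being taken to follow the same course as the closed flask.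

3. **The stall.** Monday's products sum to 39.0 % at 3.00 d. Had the level fallen by that much and no further, the integral would give 50.7 %, but the share reads 66.7 %, higher. My reckoning therefore keeps the full integral, with substrate leaving by some unread way.

4. **The tanks.** In my reckoning, which leaves the unread way out of this balance, each tank holds one level, set by feed against both steps: 0.0265 M in winter and 0.00800 M in dusk. The shares are then 75.6 % for winter and 91.1 % for dusk, which puts dusk first.

The forecast also chose dusk, with 60 % for summer, 60 % for dawn, 63 % for winter and 71 % for dusk, holding that “Stalling slows both paths equally, so selectivity depends only on substrate level.”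

The flasks give 65.2 % in summer, 65.2 % in dawn, 80.7 % in winter and 91.8 % in dusk, so the best is dusk.

    substrate → ring (k = 0.0165 h⁻¹)
    2 substrate → open dimer (k = 0.118 M⁻¹ h⁻¹)
    substrate + open dimer → open trimer (k = 0.0863 M⁻¹ h⁻¹)
    substrate ⇌ dormant form (K = 3.00, k = 0.0369 h⁻¹)
    substrate + ring ⇌ idle adduct, settled at all times (K = 93.4 M⁻¹)

Substrate's half-life, each reaction taken alone, is 0.78 d towards the dormant form (forward rate only, the way back not counted) and 1.8 d towards ring, shorter for the dormant form, and in winter substrate stood at 0.0156 M, below the 0.0265 M reckoned and below the crossing level. At that winter level the crossing level gives 84.0 % against the tank's 80.7 %, and the closed form for Wednesday's charge gives 78.1 % against a simulated 78.8 % for that charge left 5.0 d.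

The runs are calculated from invented constants; scatter was added.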